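The synthesis rests on cutting the diaryl ketone between its carbonyl carbon and ring A (the halogenated ring). Two features are exploited. C1 of ring A lies between the C2–OMe and C6–OH oxygens and is the only unsubstituted ring atom of the Cl/Me/Br-laden, MOM-protected precursor. On ring B the ketone and formyl carbons are ortho neighbours. The key step deprotonates that lone C–H with an amide base (C–Br untouched) and adds the aryllithium to a 7-prenylphthalide. This temporary γ-lactone holds the ring B carbonyl coplanar and unshielded, stops after one addition and delivers the future formyl carbon as CH2OH. Oxidation and global MOM removal finish the route.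

Key step: step 8

Remark: the target has no stereocentre and its aryl–CO axes are taken as freely rotating. It is therefore treated as achiral, and no step has to set configuration.

Step 1
Reactants: 1 3-methoxy-5-methylphenol (orcinol monomethyl ether)
Product: 2 2-chloro-5-methoxy-3-methylphenol
Conditions: SO2Cl2 (1.0 equiv), 2,2,6,6-tetramethylpiperidine (5 mol %), toluene, 0 °C → rt
Reagents that add atoms: sulfuryl chloride, O=S(=O)(Cl)Cl
Why: Amine-catalysed ortho-selective electrophilic chlorination of a phenol: the N-chloroamine formed in situ is guided to the OH by hydrogen bonding, and of the two ortho carbons the one next to CH3 (also para to OMe) should react far faster than the carbon squeezed between the two oxygens.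

Step 2
Reactants: 2 2-chloro-5-methoxy-3-methylphenol
Product: 3 4-bromo-2-chloro-5-methoxy-3-methylphenol
Conditions: NBS (1.0 equiv), MeCN, 0 °C, dark
Reagents that add atoms: N-bromosuccinimide, O=C1CCC(=O)N1Br
Why: Electrophilic aromatic bromination with NBS in a polar solvent should go para to the OH (ortho to OMe), following the usual pattern of orcinol derivatives in which both carbons flanking the methyl group are halogenated before the carbon between the oxygens.

Step 3
Reactants: 3 4-bromo-2-chloro-5-methoxy-3-methylphenol
Product: 4 2-bromo-4-chloro-1-methoxy-5-(methoxymethoxy)-3-methylbenzene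
Conditions: MOMCl, i-Pr2NEt, CH2Cl2, 0 °C → rt
Reagents that add atoms: chloromethyl methyl ether (MOMCl), COCCl
Why: O-Alkylation of the phenol (Williamson type) installs an acetal that removes the acidic proton and acts with the OMe group as the second directing group of the later metalation.

Step 4
Reactants: 5 methyl 3,5-dihydroxybenzoate
Product: 6 methyl 3,5-bis(methoxymethoxy)benzoate
Conditions: MOMCl (2.5 equiv), i-Pr2NEt, CH2Cl2, 0 °C → rt
Reagents that add atoms: chloromethyl methyl ether (MOMCl), COCCl
Why: Twofold O-alkylation of the phenols (Williamson type) gives acetals that tolerate NBS and magnesium, zinc and lithium reagents and can leave together with the ring A acetal at the end.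

Step 5
Reactants: 6 methyl 3,5-bis(methoxymethoxy)benzoate
Product: 7 methyl 2,6-dibromo-3,5-bis(methoxymethoxy)benzoate
Conditions: NBS (2.1 equiv), MeCN, 0 °C → rt
Reagents that add atoms: N-bromosuccinimide, O=C1CCC(=O)N1Br
Why: Twofold electrophilic aromatic bromination of a resorcinol diether should take the two equivalent positions ortho/para to the oxygens (C2 and C6) rather than C4 between them, and NBS keeps the medium neutral for the acetals.

Step 6
Reactants: 7 methyl 2,6-dibromo-3,5-bis(methoxymethoxy)benzoate
Product: 10 7-bromo-4,6-bis(methoxymethoxy)isobenzofuran-1(3H)-one, via arylmagnesium chloride 8 (not isolated), via chloromagnesium alkoxide 9 (not isolated)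
Conditions: i-PrMgCl·LiCl (1.05 equiv), THF, −20 °C; (CH2O)n, −20 °C → rt; aq NH4Cl
Reagents that add atoms: paraformaldehyde (reacts as formaldehyde), C=O
Why: Br/Mg exchange with the turbo-Grignard reagent is accelerated by the flanking ester and OMOM groups and by the second bromine, so one equivalent should desymmetrise 7; Grignard addition to formaldehyde and spontaneous lactonisation of alkoxide 9 onto the neighbouring ester then close the five-membered ring (5-exo-trig).

Step 7
Reactants: 10 7-bromo-4,6-bis(methoxymethoxy)isobenzofuran-1(3H)-one
Product: 11 4,6-bis(methoxymethoxy)-7-(3-methylbut-2-en-1-yl)isobenzofuran-1(3H)-one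
Conditions: prenylZnBr (1.3 equiv; from prenyl bromide, Zn, LiCl, THF), Pd(OAc)2 (2 mol %), CPhos (4 mol %), THF, rt
Reagents that add atoms: prenylzinc bromide, CC(C)=CC[Zn]Br (made from prenyl bromide, CC(C)=CCBr, and zinc)
Why: Negishi coupling of a 3,3-disubstituted allylzinc halide under Pd/CPhos is linear-selective, so C–C bond formation at the unsubstituted allyl terminus should give the prenyl and not the reverse-prenyl arene, oxidative addition being helped by the ortho lactone carbonyl, which itself is inert to the zinc reagent at room temperature.

Step 8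
Reactants: 4 2-bromo-4-chloro-1-methoxy-5-(methoxymethoxy)-3-methylbenzene; 11 4,6-bis(methoxymethoxy)-7-(3-methylbut-2-en-1-yl)isobenzofuran-1(3H)-one
Product: 14 [3-bromo-5-chloro-2-methoxy-6-(methoxymethoxy)-4-methylphenyl][2-(hydroxymethyl)-3,5-bis(methoxymethoxy)-6-(3-methylbut-2-en-1-yl)phenyl]methanone, via aryllithium 12 (not isolated), via lithium lactolate 13 (not isolated)
Conditions: 4 (1.3 equiv), LiTMP (1.25 equiv; from 2,2,6,6-tetramethylpiperidine, n-BuLi), THF, −78 → −40 °C; 11 (1.0 equiv), THF, −78 → −40 °C; AcOH, −78 °C
Reagents that add atoms: none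
Why: LiTMP removes the only ring hydrogen of 4, which sits between the OMe and OMOM oxygens (cooperative directed ortho-metalation, further acidified by the meta Cl and Br), and as a non-nucleophilic amide it does not enter into Br/Li exchange; aryllithium 12, with lithium held by two ortho oxygens, is the most stabilised aryl anion available, so bromine migration has no driving force. 12 then attacks the lactone carbonyl of 11 from its open π-face to give lithium lactolate 13, and protonation lets the hemiketal open to hydroxy ketone 14 (in equilibrium with its lactol). The closest known reaction type is the addition of aryllithium or aryl Grignard reagents to phthalides, the standard entry to 2-(hydroxymethyl)benzophenones and 1-arylisobenzofurans. No ring is closed: the temporary five-membered lactone is opened, and the only new stereocentre, the lactolate carbon of 13, forms as a racemate and vanishes on ring opening. The step needs mono-addition, and carbonyl attack rather than proton abstraction from C3–H2 or from the benzylic–allylic CH2 of 11: the first is secured because 13 stays closed at low temperature and the derived tetra-ortho-substituted ketone is too shielded for a second attack, the second because the ring holds the C=O coplanar with ring B, so that the prenyl and CH2O neighbours lie in the carbonyl plane instead of blocking its faces as they do in a twisted 2,6-disubstituted benzoate.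

Step 9
Reactants: 14 hydroxy ketone
Product: 15 2-[3-bromo-5-chloro-2-methoxy-6-(methoxymethoxy)-4-methylbenzoyl]-4,6-bis(methoxymethoxy)-3-(3-methylbut-2-en-1-yl)benzaldehyde
Conditions: Dess–Martin periodinane (1.3 equiv), CH2Cl2, 0 °C → rt
Reagents that add atoms: none
Why: Dess–Martin oxidation of the primary benzylic alcohol, which drains any lactol tautomer through the open form, should stop at the aldehyde and leave the alkene, the acetals and the aryl halides untouched.

Step 10
Reactants: 15 tris-MOM keto aldehyde
Product: 16 Pestalone H, 2-(3-bromo-5-chloro-6-hydroxy-2-methoxy-4-methylbenzoyl)-4,6-dihydroxy-3-(3-methylbut-2-en-1-yl)benzaldehyde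
Conditions: 3 M aq HCl, THF, 40 °C
Reagents that add atoms: none
Why: Acid-catalysed acetal hydrolysis should remove all three MOM groups in one operation under the dilute-acid conditions commonly tolerated by ortho-prenylphenols, while basic media, which could trigger a Cannizzaro–Tishchenko-type isomerisation of the keto aldehyde to a phthalide, are avoided.

Compound list
1 | 3-methoxy-5-methylphenol | COc1cc(C)cc(O)c1 | starting material
2 | 2-chloro-5-methoxy-3-methylphenol | COc1cc(C)c(Cl)c(O)c1 | intermediate
3 | 4-bromo-2-chloro-5-methoxy-3-methylphenol | COc1cc(O)c(Cl)c(C)c1Br | intermediate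
4 | 2-bromo-4-chloro-1-methoxy-5-(methoxymethoxy)-3-methylbenzene | COCOc1cc(OC)c(Br)c(C)c1Cl | intermediate
5 | methyl 3,5-dihydroxybenzoate | COC(=O)c1cc(O)cc(O)c1 | starting material
6 | methyl 3,5-bis(methoxymethoxy)benzoate | COCOc1cc(OCOC)cc(C(=O)OC)c1 | intermediate
7 | methyl 2,6-dibromo-3,5-bis(methoxymethoxy)benzoate | COC(=O)c1c(Br)c(OCOC)cc(OCOC)c1Br | intermediate
8 | [3-bromo-2-(methoxycarbonyl)-4,6-bis(methoxymethoxy)phenyl]magnesium chloride (not isolated) | COC(=O)c1c(Br)c(OCOC)cc(OCOC)c1[Mg]Cl | intermediate
9 | chloromagnesium alkoxide of methyl 2-bromo-6-(hydroxymethyl)-3,5-bis(methoxymethoxy)benzoate (not isolated) | COC(=O)c1c(Br)c(OCOC)cc(OCOC)c1CO[Mg]Cl | intermediate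
10 | 7-bromo-4,6-bis(methoxymethoxy)isobenzofuran-1(3H)-one | O=C1OCc2c1c(Br)c(OCOC)cc2OCOC | intermediate
11 | 4,6-bis(methoxymethoxy)-7-(3-methylbut-2-en-1-yl)isobenzofuran-1(3H)-one | O=C1OCc2c1c(CC=C(C)C)c(OCOC)cc2OCOC | intermediate
12 | [3-bromo-5-chloro-2-methoxy-6-(methoxymethoxy)-4-methylphenyl]lithium (not isolated) | COCOc1c([Li])c(OC)c(Br)c(C)c1Cl | intermediate
13 | lithium 1-aryl-4,6-bis(methoxymethoxy)-7-prenyl-1,3-dihydroisobenzofuran-1-olate, racemic (not isolated) | [Li]OC1(OCc2c1c(CC=C(C)C)c(OCOC)cc2OCOC)c1c(OC)c(Br)c(C)c(Cl)c1OCOC | intermediate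
14 | [3-bromo-5-chloro-2-methoxy-6-(methoxymethoxy)-4-methylphenyl][2-(hydroxymethyl)-3,5-bis(methoxymethoxy)-6-(3-methylbut-2-en-1-yl)phenyl]methanone | COCOc1c(Cl)c(C)c(Br)c(OC)c1C(=O)c1c(CO)c(OCOC)cc(OCOC)c1CC=C(C)C | intermediate
15 | 2-[3-bromo-5-chloro-2-methoxy-6-(methoxymethoxy)-4-methylbenzoyl]-4,6-bis(methoxymethoxy)-3-(3-methylbut-2-en-1-yl)benzaldehyde | COCOc1c(Cl)c(C)c(Br)c(OC)c1C(=O)c1c(C=O)c(OCOC)cc(OCOC)c1CC=C(C)C | intermediate
16 | Pestalone H | COc1c(Br)c(C)c(Cl)c(O)c1C(=O)c1c(C=O)c(O)cc(O)c1CC=C(C)C | target

Total step count: 10. Longest linear sequence: 7 steps (steps 4–10, from 5).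

Steps most likely to fail

Step 8. The hindered aryllithium may act as a base toward the C3 methylene or the benzylic–allylic methylene of the lactone instead of adding. Bromine may also scramble between aryl anions during the metalation. The fallback replaces both partners by known chemistry; it sets out from 11 and 3 and comes back at 15.
- Lactone 11 is reduced with DIBAL-H (toluene, −78 °C) to 4,6-bis(methoxymethoxy)-7-(3-methylbut-2-en-1-yl)-1,3-dihydroisobenzofuran-1-ol F1, whose open form is a far more electrophilic benzaldehyde.
- Phenol 3 is iodinated at its last free position (NIS, MeCN) to 4-bromo-2-chloro-6-iodo-5-methoxy-3-methylphenol F2.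
- This is protected (MOMCl, i-Pr2NEt) as 2-bromo-4-chloro-6-iodo-1-methoxy-5-(methoxymethoxy)-3-methylbenzene F3.
- Iodine-selective exchange (i-PrMgCl·LiCl, THF, −40 °C) converts it, without any amide base, into [3-bromo-5-chloro-2-methoxy-6-(methoxymethoxy)-4-methylphenyl]magnesium chloride F4.
- Two equivalents of this Grignard reagent are used; the first deprotonates the lactol and is recovered as 4. Addition to the lactol's aldehyde form should give the racemic benzhydrol-type diol F5.
- A double Swern oxidation should then give 15. Both hydroxy groups are activated before the base is added, so no lactol can be over-oxidised to a phthalide.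

Step 6. The Br/Mg exchange may be sluggish or go twice on the electron-rich ring, and slowly depolymerising paraformaldehyde may capture the Grignard reagent poorly. The fallback builds the same lactone by electrophilic substitution instead of organometallic chemistry; it sets out from 5 and comes back at 10.
- Vilsmeier–Haack formylation of 5 (POCl3, DMF) should give methyl 2-formyl-3,5-dihydroxybenzoate F6.
- NBS should brominate the remaining position ortho/para to the hydroxy groups next to the ester, giving methyl 2-bromo-6-formyl-3,5-dihydroxybenzoate F7.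
- MOMCl/i-Pr2NEt gives methyl 2-bromo-6-formyl-3,5-bis(methoxymethoxy)benzoate F8.
- NaBH4 in MeOH reduces the aldehyde, and the resulting alkoxide lactonises onto the ester to give 10.

Step 10. Once the phenol next to the prenyl group is set free, proton-catalysed addition of that OH to the double bond (chroman formation) may compete. The hindered acetals may also cleave incompletely. The fallback avoids Brønsted acid by exchanging the protecting groups instead of hydrolysing them; it sets out from 15 and comes back at 16.
- TMSOTf and 2,2′-bipyridyl (CH2Cl2, 0 °C) convert the aryl MOM acetals, in a buffered medium, into the tris(trimethylsilyl) ether of Pestalone H F9.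
- Water at neutral pH then desilylates this ether to 16.

Further compounds
F1 | step 8 | 4,6-bis(methoxymethoxy)-7-(3-methylbut-2-en-1-yl)-1,3-dihydroisobenzofuran-1-ol | OC1OCc2c1c(CC=C(C)C)c(OCOC)cc2OCOC
F2 | step 8 | 4-bromo-2-chloro-6-iodo-5-methoxy-3-methylphenol | COc1c(Br)c(C)c(Cl)c(O)c1I
F3 | step 8 | 2-bromo-4-chloro-6-iodo-1-methoxy-5-(methoxymethoxy)-3-methylbenzene | COCOc1c(I)c(OC)c(Br)c(C)c1Cl
F4 | step 8 | [3-bromo-5-chloro-2-methoxy-6-(methoxymethoxy)-4-methylphenyl]magnesium chloride | COCOc1c([Mg]Cl)c(OC)c(Br)c(C)c1Cl
F5 | step 8 | [3-bromo-5-chloro-2-methoxy-6-(methoxymethoxy)-4-methylphenyl][2-(hydroxymethyl)-3,5-bis(methoxymethoxy)-6-(3-methylbut-2-en-1-yl)phenyl]methanol (racemic) | COCOc1c(Cl)c(C)c(Br)c(OC)c1C(O)c1c(CO)c(OCOC)cc(OCOC)c1CC=C(C)C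
F6 | step 6 | methyl 2-formyl-3,5-dihydroxybenzoate | COC(=O)c1cc(O)cc(O)c1C=O
F7 | step 6 | methyl 2-bromo-6-formyl-3,5-dihydroxybenzoate | COC(=O)c1c(Br)c(O)cc(O)c1C=O
F8 | step 6 | methyl 2-bromo-6-formyl-3,5-bis(methoxymethoxy)benzoate | COC(=O)c1c(Br)c(OCOC)cc(OCOC)c1C=O
F9 | step 10 | tris(trimethylsilyl) ether of Pestalone H | COc1c(Br)c(C)c(Cl)c(O[Si](C)(C)C)c1C(=O)c1c(C=O)c(O[Si](C)(C)C)cc(O[Si](C)(C)C)c1CC=C(C)C
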